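Look at what is left in the last readings: 0.6% of the substrate in Thursday's run at 10.0 min, 0% in Wednesday's run at 10.0 min. So the last readings of the two runs can be set side by side.

common to all: substrate 0.13 M
- Thursday's: first nucleophile 1.5 equiv; second nucleophile 1 equiv; run made earlier
- Wednesday's: first nucleophile 1.5 equiv; second nucleophile 1.5 equiv; run made earlier
- flask: first nucleophile 1.50 equiv; second nucleophile 2.00 equiv; time 15 min

- Thursday's (time / min: other capture product / %, target / %, substrate / %): 0.667: 29.9, 42.2, 5.9; 1.33: 35.8, 42.3, 3.6; 2.50: 43.0, 43.4, 1.5; 5.00: 48.3, 44.9, 1.5; 10.0: 52.1, 45.2, 0.6
- Wednesday's (time / min: other capture product / %, target / %, substrate / %): 2.00: 50.6, 38.7, 1.8; 4.00: 56.2, 39.9, 1.1; 5.00: 56.7, 41.0, 0; 8.00: 58.2, 41.3, 0.2; 10.0: 59.4, 40.1, 0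

(scatter of a reading: 0.5 percentage points)

- percent here means substrate units held: one idle adduct counts as two
- what is said of target includes idle adduct
- steps under discussion: substrate <-> intermediate; first nucleophile + intermediate -> target; second nucleophile + intermediate -> other capture product; 2 first nucleophile -> homo dimer; substrate + target <-> idle adduct
- in an amount of target, one idle adduct counts as one target

1. share of other capture product in other capture product plus target at 0.25 s
2. share of other capture product in other capture product plus target at 15 min

Call other capture product over target the odds. The last readings give 1.15 on Thursday and 1.48 on Wednesday.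

Ada argues at the blackboard that the two capture rates go as [first nucleophile][intermediate] and [second nucleophile][intermediate], so [intermediate] cancels and the odds follow the charge of second nucleophile. Scaling Wednesday's run to the new flask gives odds of 1.98, a share of 66.4%.

Ben objects that the same scaling takes Thursday's odds to 1.73 on Wednesday, where 1.48 was read. Between 0.667 min and 10.0 min of Thursday's run, other capture product gains 22 percentage points and target 3 points. His forecast says “the first nucleophile is evidently lost quickly”, and it gives 38% (22% to 50%) early and 62.5% (60.5% to 65%) at the end.

My own reckoning takes the odds step, the rise of the end odds for 0.500 equiv more second nucleophile: 0.329. Added once more, it gives 1.81, a share of 64.4%, above the forecast's value but within its range.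

The flask gives 37.8% early and 63.1% at the end, below Ada's share; its odds of 1.71 make the last step 0.230.

    substrate ⇌ intermediate (K = 0.0870, k = 0.670 s⁻¹)
    first nucleophile + intermediate → target (k = 13.0 L mol⁻¹ s⁻¹)
    second nucleophile + intermediate → other capture product (k = 5.70 L mol⁻¹ s⁻¹)
    2 first nucleophile → homo dimer (k = 0.630 L mol⁻¹ s⁻¹)
    substrate + target ⇌ idle adduct, settled at all times (K = 170 L mol⁻¹)

Ada's view holds at 0.25 s: the flask with 5.00 equiv of second nucleophile has 2.50 times this flask's odds, on 2.50 times its charge. Just after the start, this flask's intermediate goes to other capture product at 0.60 of its rate to target, but half of the homo dimer turnover is done by 0.0522 min and half of the other capture turnover by 0.173 min. Going down instead, the flask with 0.500 equiv is reckoned at 0.824, a share of 45.2%, and stands at 44.0%.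

(All runs were generated by integration from invented constants; scatter was added.)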